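In a one-step world target would climb to an end value and stay there. These runs don't do that, so the question is when the climb hands over to something else.

the same everywhere: starting material 0.15 M

|  | reagent | second substrate | remark | time |
|---|---|---|---|---|
| north-west | 0.18 M | 0.20 M | run made earlier |  |
| north-east | 0.18 M | 0.45 M | run made earlier |  |
| west | 0.090 M | 0.30 M | run made earlier |  |
| flask | 0.180 M | 0.300 M |  | 6.0 d |

- north-west (time / d: target / %, starting material / %): 0.0347: 65, 38; 0.104: 69, 25; 0.333: 68, 34; 1.04: 53, 47; 4.00: 28, 69
- north-east (time / d: target / %, starting material / %): 0.0347: 58, 46; 0.104: 60, 39; 0.333: 54, 50; 1.04: 37, 65; 4.00: 10, 91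
- west (time / d: target / %, starting material / %): 0.0347: 31, 62; 0.104: 40, 64; 0.333: 34, 63; 1.04: 29, 75; 4.00: 10, 90

(standard deviation of a reading: 2 percentage points)

- the numbers in the tables scatter by 2 percentage points (one standard deviation)

* time, not beyond 6.0 d, at which the flask holds most target
* the amount of target, in percent of the starting material charged, at that time
* the first time at which target reaches 34%, in the same percent

Does target stay? No: in the north-west run it goes from 53% at 1.04 d to 28% at 4.00 d, while starting material comes back from 47% to 69%.

How fast is the fall? Call g the pseudo-first-order fall rate, the logarithm of the ratio of those two target readings over the time between them. It reads 0.216 /d north-west, 0.442 /d north-east and 0.360 /d west.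

What does g follow? Divided by the second substrate charged, these give 1.08 /M/d, 0.982 /M/d and 1.20 /M/d. Their mean is D, the drain constant: fall rate of target per molar of second substrate charged, 1.09 /M/d.

But the west run had half the reagent; doesn't that count? I can't tell: its last reading of 10% carries a scatter of 2 percentage points.

So where does the flask cross over? Its g is 0.326 /d, so its fall time 1/g is 3.07 d, far longer than 0.104 d, where the north-west reading stands highest. I put the peak near that time. A straight line in second substrate between the north-west and north-east readings gives 65.4% there and 62.2% at 0.0347 d. A curve bending over from zero should therefore reach 34% earlier than 0.455 h, by my estimate.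

The forecast says 0.1 d (0.05 d to 0.2 d), 65% (61% to 69%) and 0.4 h (0.2 h to 0.7 h), with “The peak comes when the reagent runs out, near 0.1 d.”

The flask gives 0.101 d, 67.6% and 0.223 h.

    starting material + reagent ⇌ target (K = 230 /M, k = 0.230 /M/min)
    2 reagent → homo dimer (k = 0.0120 /M/min)
    second substrate + reagent → second product (k = 0.0370 /M/min)

By 0.101 d the flask held target at 67.6%, second product at 0.0587 M and homo dimer at 0.00540 M, with reagent at 5.05% of its charge. From then until 6.0 d, second substrate in the flask fell from 80.4% to 49.9% of its charge and target went back to starting material, ending at 11.7%, while reagent, the limiting reagent, stood at 0.272% of its charge at that end. D applied to 67.6% over 6.0 d gives 9.56% for the flask. In a neighbour flask like this one but with its charge of second substrate at 0.075 M, D applied to its best of 80.8% gives 49.5%, and that neighbour ends at 52.6%.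

The numbers in the tables stem from a simulated flask with made-up constants, and the scatter is random.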